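## The problem

The target is a flavonol, 3,5,7-trihydroxy-2-(4-methoxyphenyl)-8-(2-methylbut-3-en-2-yl)-4H-chromen-4-one. Ring A is a phloroglucinol nucleus with free hydroxyls at C5 and C7, ring C is a 4-pyranone with a hydroxyl at C3, and ring B is a 4-methoxyphenyl group on C2. A reverse prenyl group sits at C8, between O1 and the C7 oxygen, so a quaternary benzylic carbon must be attached to one specific carbon of a ring whose three oxygens start out equivalent. Attachment at C6, or attachment as a normal prenyl group, are the errors to exclude. The molecule has no stereocentre and no stereogenic double bond, so the whole task is one of regio- and chemoselectivity. Three hydroxyls must be set free at the end beside an aryl methyl ether that has to stay, which rules out methyl ethers as protecting groups. The terminal vinyl group rules out hydrogenolysis and strong acid (cyclisation onto the C7 hydroxyl, hydration). Ring A is open to electrophilic halogenation and the free flavonol is air-sensitive in base, so the C3 hydroxyl should be unveiled late. The feature that opens the key step is that C2=C3 is the enol ether double bond on O1: it is the olefination product of a 4-methoxybenzoate of the C8a oxygen, and C3 with its oxygen is a single carbon between the acyl carbon C4 and C2.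

## Retrosynthesis

**Protecting groups (16 from 15 from 14).** The O–C bonds of two methoxymethyl ethers (O5, O7) and of a 2-(trimethylsilyl)ethyl ether (O3) are cut. The C3 oxygen arrives on the ylide carbon, so its substituent must be one the phosphonium salt 11 already carries and that leaves without touching the 4'-methyl ether or the vinyl group; the silylethyl group leaves with fluoride. Methoxymethyl ethers survive heat, amine bases, the ylide and buffered oxidation, and come off in dilute acid. Fluoride is used first, on the neutral molecule 14, and acid last, so that the free phenols of 16 see no further reagent.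

**Ring C (14 from 10 and 12).** The bonds C3–C4 and C2=C3 are cut. The neighbouring cuts through O1–C2 (chalcone or diketone routes) either close the ring through the most hindered oxygen of ring A or bring in the C3 oxygen by a separate oxidation of a molecule that holds a second alkene and an electron-rich arene. Here O1–C2 is taken over intact from an ester. The precursor falls into acid chloride 10, which already holds rings A and B, and the one-carbon ylide 12, made in the flask from commercial salt 11. The forward reaction must acylate 12 at the acid chloride only, and the keto ylide 13 so formed must olefinate the aryl ester next to it.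

**Carboxyl activation (10 from 9 from 8).** The C–Cl bond and then one C–O bond of the carboxyl group are cut, leading back to aldehyde 8. The acid chloride has to be made without hydrogen chloride because of the acetals. The aldehyde is oxidised only after the phenol is acylated, since a free electron-rich phenol would not survive the Pinnick oxidation.

**Ring B attachment (8 from 6 and 7).** The ester bond between the C8a oxygen and the aroyl carbon is cut. Acylation is the least demanding way to load a phenol that is chelated and flanked by a quaternary carbon, and acid chloride 7 is a commercial reagent.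

**The C4 carbon (6 from 5).** The bond from C4a to the formyl carbon is cut. Phenol 5 has a single free ortho position, so an ortho-specific formylation through the magnesium phenoxide can only give 6. Direct carboxylation would save the later oxidation but is less reliable on this hindered phenol and is kept as a reserve.

**The quaternary carbon (5 from 4, 4 from 2 and 3, 2 from 1).** The bond from C8 to the quaternary carbon is cut by a [3,3] shift, which leads to prenyl ether 4 and from there to phenol 2 and bromide 3. The rearrangement inverts the allyl unit, so the normal prenyl ether gives the reverse prenyl group, and the two ortho positions of 4 are equivalent. The forward reaction must stop at the ortho phenol and not carry the group on to the para position. Phenol 2 comes from 1 by twofold protection; because the three hydroxyls of 1 are equivalent there is only one bis-ether.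

## Roads not taken

Alternative 1: The cut is C3–C4 of a 3-hydroxyflavanone. In the forward direction the dialdehyde A2, 4,6-bis(methoxymethoxy)-2-[1-(4-methoxyphenyl)-2-oxoethoxy]-3-(2-methylbut-3-en-2-yl)benzaldehyde, would be treated with a thiazolium-derived carbene. The carbene turns one formyl group into an acyl anion equivalent that adds to the other, closing ring C as the trans 3-hydroxyflavanone A1. Dehydrogenation of A1 and acetal removal would finish the synthesis.
- Merits: the step is catalytic, mild and of a known reaction class for chromanones. A2 would come from the same salicylaldehyde 6. Either acyloin regioisomer would converge on the flavonol after oxidation. The step count from 6 is about the same as in the chosen plan.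
- Weak points: O1–C2 has to be made by alkylation of the phenol of 6, which is chelated and flanked by a quaternary carbon, with a secondary benzylic electrophile. A2 holds an enolisable α-aryloxy aldehyde beside a di-ortho-substituted, electron-rich aryl aldehyde that is slow to engage the carbene. Two stereocentres are built only to be erased.
- Comparison: in precedent this road is the safer one, and that is conceded. The chosen plan sets against it that O1–C2 is made by acylation, that the flavonol oxidation level is reached directly with O3 already differentiated, and that no redox adjustment at C2/C3 follows the ring closure.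

Alternative 2: The cut is at the two C–CH3 bonds of the quaternary carbon. The enolate of benzofuranone A4, 4,6-bis(methoxymethoxy)-1-benzofuran-2(3H)-one, would be C-methylated twice to give A3. Reduction of the lactone and methylenation would then give phenol 5.
- Merits: the quaternary carbon is tied to its ring position by the lactone, so there is no ortho/para question. In this respect it is better than the Claisen rearrangement.
- Weak points: it solves only what steps 2 and 3 solve and says nothing about ring C. A4 needs its own synthesis from 1. O-methylation of the electron-rich enolate competes. The neopentyl lactol must be methylenated. The count rises by at least three steps.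
- Comparison: the chosen plan sets against it a two-step installation from 2 with two equivalent ortho positions.

Alternative 3: The cut removes ring A (C5–C6, C7–C8 and C4a–C5). Diazo ketone A6, 6-(2-diazo-3,3-dimethylpent-4-enoyl)-3-(methoxymethoxy)-2-(4-methoxyphenyl)-4H-pyran-4-one, would undergo Wolff rearrangement to a ketene. The ketene would add the siloxyalkyne A7, the cyclobutenone would open, and the dienylketene would close onto the pyranone to give A5.
- Merits: it is the most convergent road. Every substituent of ring A, including the C8 quaternary group and differentiated oxygens at C5 and C7, is placed by the mechanism.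
- Weak points: A6 is a fully substituted pyranone with a diazo carbon next to a quaternary centre and is long to make. A ketene with a tertiary alkyl group is hindered in the [2+2] step. The pyranone chromophore is itself photoreactive. A benzannulation on a pyranonyl ketene is without precedent.
- Comparison: it is better in regiocontrol and convergence. The chosen plan sets against it that ring A is bought as 1 and that the whole route is ten linear steps.

Key step: step 8

## Route

Assumption: the target has no stereocentre, so no SMILES string of the main route carries a stereodescriptor; salt 11, bromide 3 and acid chloride 7 are taken as purchased reagents.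

Step 1
Reactants: 1 benzene-1,3,5-triol (phloroglucinol)
Product: 2 3,5-bis(methoxymethoxy)phenol
Conditions: MeOCH2Cl (2.0 equiv), i-Pr2NEt (2.2 equiv), DMF, 0 °C → rt; chromatography
Reagents that add atoms: chloromethyl methyl ether, COCCl
Why: O-alkylation of a symmetrical triphenol with a hard electrophile under amine base; the three hydroxyls are equivalent, so only one bis-ether exists and the mono- and tris-ethers are separable by polarity.

Step 2
Reactants: 2 3,5-bis(methoxymethoxy)phenol; 3 1-bromo-3-methylbut-2-ene
Product: 4 1,3-bis(methoxymethoxy)-5-[(3-methylbut-2-en-1-yl)oxy]benzene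
Conditions: K2CO3, acetone, rt → 40 °C
Reagents that add atoms: none
Why: Williamson ether synthesis; a carbonate base in a polar aprotic solvent favours O- over C-alkylation, and substitution occurs at the primary allylic carbon.

Step 3
Reactants: 4 1,3-bis(methoxymethoxy)-5-[(3-methylbut-2-en-1-yl)oxy]benzene
Product: 5 3,5-bis(methoxymethoxy)-2-(2-methylbut-3-en-2-yl)phenol
Conditions: PhNEt2, 185 °C, sealed tube, argon; stopped when 4 is consumed
Reagents that add atoms: none
Why: Aromatic Claisen rearrangement; the [3,3] shift to either of two equivalent ortho carbons inverts the allyl unit and creates the quaternary carbon, and the amine solvent should speed enolisation of the ortho dienone so that the phenol is fixed before a further shift to the para position.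

Step 4
Reactants: 5 3,5-bis(methoxymethoxy)-2-(2-methylbut-3-en-2-yl)phenol
Product: 6 2-hydroxy-4,6-bis(methoxymethoxy)-3-(2-methylbut-3-en-2-yl)benzaldehyde
Conditions: MgCl2, Et3N, (CH2O)n, MeCN, reflux; aq. citric acid work-up
Reagents that add atoms: formaldehyde (as paraformaldehyde), C=O
Why: Casnati–Skattebøl ortho-formylation; formaldehyde is delivered inside the magnesium phenoxide to the only free ortho carbon, and a second formaldehyde takes up hydride to give the aldehyde; the conditions are basic and leave the acetals alone.

Step 5
Reactants: 6 2-hydroxy-4,6-bis(methoxymethoxy)-3-(2-methylbut-3-en-2-yl)benzaldehyde; 7 4-methoxybenzoyl chloride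
Product: 8 2-formyl-3,5-bis(methoxymethoxy)-6-(2-methylbut-3-en-2-yl)phenyl 4-methoxybenzoate
Conditions: Et3N, DMAP (0.2 equiv), CH2Cl2, 0 °C → rt
Reagents that add atoms: none
Why: DMAP-catalysed O-acylation; the acylpyridinium ion is reactive enough for a phenol that is chelated to the formyl group and flanked by the quaternary carbon, and the aldehyde has no enolisable hydrogen.

Step 6
Reactants: 8 2-formyl-3,5-bis(methoxymethoxy)-6-(2-methylbut-3-en-2-yl)phenyl 4-methoxybenzoate
Product: 9 2-[(4-methoxybenzoyl)oxy]-4,6-bis(methoxymethoxy)-3-(2-methylbut-3-en-2-yl)benzoic acid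
Conditions: NaClO2, NaH2PO4, 2-methylbut-2-ene (20 equiv), t-BuOH/THF/H2O, 0 °C → rt
Reagents that add atoms: NaClO2 (sodium chlorite), [Na+].[O-]Cl=O
Why: Pinnick oxidation; the buffered medium spares the aryl ester and the acetals, and the trisubstituted scavenger alkene should take up hypochlorous acid faster than the monosubstituted vinyl group or ring A.

Step 7
Reactants: 9 2-[(4-methoxybenzoyl)oxy]-4,6-bis(methoxymethoxy)-3-(2-methylbut-3-en-2-yl)benzoic acid
Product: 10 2-(chlorocarbonyl)-3,5-bis(methoxymethoxy)-6-(2-methylbut-3-en-2-yl)phenyl 4-methoxybenzoate
Conditions: Me2C=C(Cl)NMe2 (1.2 equiv), CH2Cl2, 0 °C → rt; volatiles removed, crude used at once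
Reagents that add atoms: 1-chloro-N,N,2-trimethylprop-1-en-1-amine, CC(C)=C(Cl)N(C)C
Why: Acid chloride formation with an α-chloroenamine; the only by-product is a neutral amide and no hydrogen chloride is set free, so the acetals, the ester and the alkene should be untouched.

Step 8
Reactants: 10 2-(chlorocarbonyl)-3,5-bis(methoxymethoxy)-6-(2-methylbut-3-en-2-yl)phenyl 4-methoxybenzoate; 11 {[2-(trimethylsilyl)ethoxy]methyl}triphenylphosphonium chloride
Product: 14 5,7-bis(methoxymethoxy)-2-(4-methoxyphenyl)-8-(2-methylbut-3-en-2-yl)-3-[2-(trimethylsilyl)ethoxy]-4H-chromen-4-one, via alkoxymethylidene phosphorane 12 (not isolated), via keto ylide 13 (not isolated)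
Conditions: 11 (2.3 equiv), NaN(SiMe3)2 (2.2 equiv), THF, −78 → 0 °C; 10 in THF added slowly at −78 °C, → rt; then PhMe added, 90 °C
Reagents that add atoms: none
Why: Proposed new method: the non-stabilised ylide 12 should attack the acid chloride carbon of 10 (C3–C4), and the acylphosphonium ion so formed is deprotonated by the second equivalent of 12 to the keto ylide 13, whose ylide carbon then adds to the neighbouring aryl ester carbonyl; the oxaphosphetane collapses with loss of the phosphine oxide to the C2=C3 bond. The closest known reaction type is the one-pot flavone synthesis from silyl esters of O-aroylsalicylic acids and a silylmethylidene phosphorane, which runs through the same kind of acyl ylide and the same intramolecular olefination of an aryl ester; new here are the alkoxy group on the ylide carbon, which makes the new alkene tetrasubstituted, and the acid chloride as acyl donor. Ring C closes at carbon by a 6-exo-trig addition to the ester C=O (C3, C4, C4a, C8a, O1 and C2 form the ring), so the O1–C2 bond is carried over from ester 8. No stereocentre is formed. The step needs chemoselectivity between the two acyl groups of 10: the acid chloride is far more electrophilic than the electron-rich, hindered 4-methoxybenzoate, and slow addition of 10 to an excess of 12 at −78 °C keeps the ylide away from the ester until it is reached from within. Loss of the aryloxide from the tetrahedral adduct would give a phosphonium ion without an α-hydrogen that can only revert, whereas collapse of the oxaphosphetane is irreversible. The alkoxy group raises the nucleophilicity of the stabilised ylide, and heating after the acylation is planned because a tetrasubstituted alkene is built.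

Step 9
Reactants: 14 5,7-bis(methoxymethoxy)-2-(4-methoxyphenyl)-8-(2-methylbut-3-en-2-yl)-3-[2-(trimethylsilyl)ethoxy]-4H-chromen-4-one
Product: 15 3-hydroxy-5,7-bis(methoxymethoxy)-2-(4-methoxyphenyl)-8-(2-methylbut-3-en-2-yl)-4H-chromen-4-one
Conditions: Bu4NF (3 equiv), THF, 50 °C, argon; aq. NH4Cl
Reagents that add atoms: none
Why: Fluoride-induced β-fragmentation of a 2-(trimethylsilyl)ethyl ether; attack at silicon releases ethene and the flavonol oxyanion, a vinylogous carboxylate and therefore a good leaving group, while methoxymethyl ethers are inert to fluoride.

Step 10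
Reactants: 15 3-hydroxy-5,7-bis(methoxymethoxy)-2-(4-methoxyphenyl)-8-(2-methylbut-3-en-2-yl)-4H-chromen-4-one
Product: 16 3,5,7-trihydroxy-2-(4-methoxyphenyl)-8-(2-methylbut-3-en-2-yl)-4H-chromen-4-one
Conditions: HCl (1 M) in MeOH, rt → 40 °C
Reagents that add atoms: none
Why: Acid-catalysed acetal exchange removes both methoxymethyl groups; the aryl methyl ether is inert, and protonation of the monosubstituted alkene would need a secondary cation, so cyclisation onto the C7 hydroxyl should be slow in dilute acid near room temperature.

## Compound list

1 | benzene-1,3,5-triol (phloroglucinol) | Oc1cc(O)cc(O)c1 | starting material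
2 | 3,5-bis(methoxymethoxy)phenol | COCOc1cc(O)cc(OCOC)c1 | intermediate
3 | 1-bromo-3-methylbut-2-ene | CC(C)=CCBr | starting material
4 | 1,3-bis(methoxymethoxy)-5-[(3-methylbut-2-en-1-yl)oxy]benzene | COCOc1cc(OCC=C(C)C)cc(OCOC)c1 | intermediate
5 | 3,5-bis(methoxymethoxy)-2-(2-methylbut-3-en-2-yl)phenol | C=CC(C)(C)c1c(O)cc(OCOC)cc1OCOC | intermediate
6 | 2-hydroxy-4,6-bis(methoxymethoxy)-3-(2-methylbut-3-en-2-yl)benzaldehyde | C=CC(C)(C)c1c(OCOC)cc(OCOC)c(C=O)c1O | intermediate
7 | 4-methoxybenzoyl chloride | COc1ccc(C(=O)Cl)cc1 | starting material
8 | 2-formyl-3,5-bis(methoxymethoxy)-6-(2-methylbut-3-en-2-yl)phenyl 4-methoxybenzoate | C=CC(C)(C)c1c(OCOC)cc(OCOC)c(C=O)c1OC(=O)c1ccc(OC)cc1 | intermediate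
9 | 2-[(4-methoxybenzoyl)oxy]-4,6-bis(methoxymethoxy)-3-(2-methylbut-3-en-2-yl)benzoic acid | C=CC(C)(C)c1c(OCOC)cc(OCOC)c(C(=O)O)c1OC(=O)c1ccc(OC)cc1 | intermediate
10 | 2-(chlorocarbonyl)-3,5-bis(methoxymethoxy)-6-(2-methylbut-3-en-2-yl)phenyl 4-methoxybenzoate | C=CC(C)(C)c1c(OCOC)cc(OCOC)c(C(=O)Cl)c1OC(=O)c1ccc(OC)cc1 | intermediate
11 | {[2-(trimethylsilyl)ethoxy]methyl}triphenylphosphonium chloride | C[Si](C)(C)CCOC[P+](c1ccccc1)(c1ccccc1)c1ccccc1.[Cl-] | starting material
12 | {[2-(trimethylsilyl)ethoxy]methylidene}triphenylphosphorane | C[Si](C)(C)CCOC=P(c1ccccc1)(c1ccccc1)c1ccccc1 | intermediate (not isolated)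
13 | 3,5-bis(methoxymethoxy)-6-(2-methylbut-3-en-2-yl)-2-{[2-(trimethylsilyl)ethoxy](triphenylphosphoranylidene)acetyl}phenyl 4-methoxybenzoate | C=CC(C)(C)c1c(OCOC)cc(OCOC)c(C(=O)C(OCC[Si](C)(C)C)=P(c2ccccc2)(c2ccccc2)c2ccccc2)c1OC(=O)c1ccc(OC)cc1 | intermediate (not isolated)
14 | 5,7-bis(methoxymethoxy)-2-(4-methoxyphenyl)-8-(2-methylbut-3-en-2-yl)-3-[2-(trimethylsilyl)ethoxy]-4H-chromen-4-one | C=CC(C)(C)c1c(OCOC)cc(OCOC)c2c(=O)c(OCC[Si](C)(C)C)c(-c3ccc(OC)cc3)oc12 | intermediate
15 | 3-hydroxy-5,7-bis(methoxymethoxy)-2-(4-methoxyphenyl)-8-(2-methylbut-3-en-2-yl)-4H-chromen-4-one | C=CC(C)(C)c1c(OCOC)cc(OCOC)c2c(=O)c(O)c(-c3ccc(OC)cc3)oc12 | intermediate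
16 | 3,5,7-trihydroxy-2-(4-methoxyphenyl)-8-(2-methylbut-3-en-2-yl)-4H-chromen-4-one | C=CC(C)(C)c1c(O)cc(O)c2c(=O)c(O)c(-c3ccc(OC)cc3)oc12 | target

## Step count and risk

Total step count: 10. Longest linear sequence: 10 steps (1 to 16).

**Step 8 (key step).** The ylide may attack the aryl ester between molecules, the keto ylide may be O-acylated by a second molecule of acid chloride, or the fully substituted stabilised ylide may add too slowly to the hindered ester, so that ring closure fails and the keto ylide is hydrolysed on work-up. The fallback uses known chemistry, sets out from acid 9 and comes back at 15. Acid 9 would be silylated (t-BuMe2SiCl, imidazole) to tert-butyldimethylsilyl 2-[(4-methoxybenzoyl)oxy]-4,6-bis(methoxymethoxy)-3-(2-methylbut-3-en-2-yl)benzoate F1. Heating F1 with [(trimethylsilyl)methylidene]triphenylphosphorane in THF, the known one-pot flavone synthesis, would give 5,7-bis(methoxymethoxy)-2-(4-methoxyphenyl)-8-(2-methylbut-3-en-2-yl)-4H-chromen-4-one F2. Lithiation of F2 at C3 with LiN(i-Pr)2 at −78 °C, trapping with B(OMe)3 and oxidation with H2O2 would then give flavonol 15, which is deprotected as in step 10.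

**Step 3.** The ortho dienone may undergo a second [3,3] shift to the para position before it enolises, the phenol may revert at high temperature and drift to the para isomer, the side chain may isomerise by the abnormal Claisen pathway, or the phenol may add to the alkene. The fallback sets out from 1 and comes back at 6; it blocks the para position with the formyl group and uses a symmetrical ether. Vilsmeier–Haack formylation of 1 (POCl3, DMF; H2O) would give 2,4,6-trihydroxybenzaldehyde F3. Alkylation of the most acidic, non-chelated hydroxyl with 3 (K2CO3, one equivalent, acetone) would give 2,6-dihydroxy-4-[(3-methylbut-2-en-1-yl)oxy]benzaldehyde F4. Its Claisen rearrangement can only reach the two equivalent ortho carbons and would give 2,4,6-trihydroxy-3-(2-methylbut-3-en-2-yl)benzaldehyde F5. Twofold protection with MeOCH2Cl and i-Pr2NEt should spare the hydroxyl that is chelated and flanked by the quaternary carbon, giving 6.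

**Step 7.** The methoxymethyl ether next to the carboxyl group may take part in the activation: its oxygen can attack the acyl carbon through a six-membered transition state with loss of the methyl group. The crude acid chloride may also decompose on concentration. The fallback sets out from 9 and comes back at 13. Acid 9 would be converted with 1,1'-carbonyldiimidazole in THF into the milder acyl donor 2-(1H-imidazole-1-carbonyl)-3,5-bis(methoxymethoxy)-6-(2-methylbut-3-en-2-yl)phenyl 4-methoxybenzoate F6. Treating F6 with two equivalents of ylide 12, a known way to acylate phosphoranes, should give keto ylide 13 and from it 14.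

**Step 6.** Hypochlorous acid may chlorinate ring A at the carbon between the two acetal oxygens, the di-ortho-substituted aldehyde may be oxidised slowly, and the acidic buffer may start to cleave the acetals. The fallback sets out from 5 and comes back at 9. Ortho-carboxylation of phenol 5 with MeOMgOCO2Me in DMF at 120 °C, followed by a cold, weakly acidic work-up, would give 2-hydroxy-4,6-bis(methoxymethoxy)-3-(2-methylbut-3-en-2-yl)benzoic acid F7. O-aroylation of F7 with 7 (Et3N, DMAP, CH2Cl2) would give acid 9 without an aldehyde oxidation.

## Further compounds

F1 | step 8 | tert-butyldimethylsilyl 2-[(4-methoxybenzoyl)oxy]-4,6-bis(methoxymethoxy)-3-(2-methylbut-3-en-2-yl)benzoate | C=CC(C)(C)c1c(OCOC)cc(OCOC)c(C(=O)O[Si](C)(C)C(C)(C)C)c1OC(=O)c1ccc(OC)cc1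
F2 | step 8 | 5,7-bis(methoxymethoxy)-2-(4-methoxyphenyl)-8-(2-methylbut-3-en-2-yl)-4H-chromen-4-one | C=CC(C)(C)c1c(OCOC)cc(OCOC)c2c(=O)cc(-c3ccc(OC)cc3)oc12
F3 | step 3 | 2,4,6-trihydroxybenzaldehyde | O=Cc1c(O)cc(O)cc1O
F4 | step 3 | 2,6-dihydroxy-4-[(3-methylbut-2-en-1-yl)oxy]benzaldehyde | CC(C)=CCOc1cc(O)c(C=O)c(O)c1
F5 | step 3 | 2,4,6-trihydroxy-3-(2-methylbut-3-en-2-yl)benzaldehyde | C=CC(C)(C)c1c(O)cc(O)c(C=O)c1O
F6 | step 7 | 2-(1H-imidazole-1-carbonyl)-3,5-bis(methoxymethoxy)-6-(2-methylbut-3-en-2-yl)phenyl 4-methoxybenzoate | C=CC(C)(C)c1c(OCOC)cc(OCOC)c(C(=O)n2ccnc2)c1OC(=O)c1ccc(OC)cc1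
F7 | step 6 | 2-hydroxy-4,6-bis(methoxymethoxy)-3-(2-methylbut-3-en-2-yl)benzoic acid | C=CC(C)(C)c1c(OCOC)cc(OCOC)c(C(=O)O)c1O
A1 | alternative 1 | (2R,3R)-3-hydroxy-5,7-bis(methoxymethoxy)-2-(4-methoxyphenyl)-8-(2-methylbut-3-en-2-yl)-2,3-dihydro-4H-chromen-4-one (trans; one enantiomer of the racemate drawn) | O[C@@H]1[C@@H](c2ccc(OC)cc2)Oc2c(C(C)(C)C=C)c(OCOC)cc(OCOC)c2C1=O
A2 | alternative 1 | 4,6-bis(methoxymethoxy)-2-[1-(4-methoxyphenyl)-2-oxoethoxy]-3-(2-methylbut-3-en-2-yl)benzaldehyde (racemic) | O=CC(c1ccc(OC)cc1)Oc1c(C(C)(C)C=C)c(OCOC)cc(OCOC)c1C=O
A3 | alternative 2 | 4,6-bis(methoxymethoxy)-3,3-dimethyl-1-benzofuran-2(3H)-one | COCOc1cc(OCOC)c2c(c1)OC(=O)C2(C)C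
A4 | alternative 2 | 4,6-bis(methoxymethoxy)-1-benzofuran-2(3H)-one | COCOc1cc(OCOC)c2c(c1)OC(=O)C2
A5 | alternative 3 | 5-hydroxy-3-(methoxymethoxy)-2-(4-methoxyphenyl)-8-(2-methylbut-3-en-2-yl)-7-{[tri(propan-2-yl)silyl]oxy}-4H-chromen-4-one | C=CC(C)(C)c1c(O[Si](C(C)C)(C(C)C)C(C)C)cc(O)c2c(=O)c(OCOC)c(-c3ccc(OC)cc3)oc12
A6 | alternative 3 | 6-(2-diazo-3,3-dimethylpent-4-enoyl)-3-(methoxymethoxy)-2-(4-methoxyphenyl)-4H-pyran-4-one | C=CC(C)(C)C(=[N+]=[N-])C(=O)c1cc(=O)c(OCOC)c(-c2ccc(OC)cc2)o1
A7 | alternative 3 | (ethynyloxy)tri(propan-2-yl)silane | C#CO[Si](C(C)C)(C(C)C)C(C)C
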